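Time is the question for this flask: in both earlier runs target stops rising within days and then sinks, and the speed of that sinking says how long the flask stays near its best.

in all of them: substrate 18 mM

| flask | reagent | remark | time |
|---|---|---|---|
| gamma | 16 mM (fed, over 6.0 h) | run made earlier |  |
| eta | 65 mM (fed, over 6.0 h) | run made earlier |  |
| flask | 32.4 mM (fed, over 6.0 h) |  | 15 d |

- gamma (time / d: target / %): 0.833: 25.8; 2.08: 38.2; 5.00: 39.3; 12.0: 33.5
- eta (time / d: target / %): 0.833: 64.4; 2.08: 67.2; 5.00: 63.3; 12.0: 59.4

(scatter of a reading: 1 percentage point)

* the moment within 15 d at which there is most target
* the amount of target, in percent of the substrate charged, at that time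
* earliest time at which at least nineteen twentieths of that best amount are there, in d
* latest time at which they still are, in d

- a reading or a percentage of target counts all its forms, free or not

Two chemists reckon the sinking in different ways.

The first works in logarithms and takes the loss as a share of the target present each day, a first-order fade. The gamma run, from 5.00 d to 12.0 d, reads 0.0228 d⁻¹. The eta run, from 2.08 d to 12.0 d, reads 0.0124 d⁻¹, so the gamma reading is twice the eta one. Their mean, 0.0176 d⁻¹, keeps this flask above the level asked for during 2.84 d after its peak.

The forecast speaks this language, “at about 1–2% of the target per day”. It gives a best of 56% at 2.8 d, held from 1.6 d to 6.5 d. That closing time is later than the 5.64 d this mean gives from the same peak.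

The second chemist subtracts instead of dividing. The gamma run loses 0.00829 d⁻¹ of the charge per day, and the eta run 0.00786 d⁻¹, equal within the scatter although the eta run holds more target. Their mean is the fade 0.00807 d⁻¹, the fraction of the charge lost as target per day, a zero-order reading. The span after the peak is then the allowed loss over the fade. For this flask, with the forecast's best, the allowed loss is 2.80%, which gives 3.47 d and a close at 6.27 d.

    substrate + reagent ⇌ target (K = 67.0 M⁻¹, k = 2.00 M⁻¹ h⁻¹)
    substrate + reagent ⇌ isomer of the product A (K = 270 M⁻¹, k = 0.640 M⁻¹ h⁻¹)
    crystals ⇌ target, rate k3*(cs3 - [target]) while solid is left; crystals form when [target] > cs3 (solubility = 1.20 mM, k = 4.00 h⁻¹)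
    target ⇌ isomer of the product B (K = 2.40, k = 0.0220 h⁻¹)

This flask reaches 60.5% at 2.94 d, and holds the level asked for from 1.64 d to 6.30 d. Its span after the peak is 3.36 d, against 3.75 d from the fade with this best and 2.84 d from the mean share. The share view keeps its ground over a loss as small as 2.80% of the charge, where a line and a curve lie close together. At 2.94 d, crystals make up 53.8% of this flask's 60.5% target. A neighbour charged with 8.1 mM of reagent falls from 17.3% to 5.81% by 15 d, a loss of 11 percentage points, while the fade counted over that whole time comes to 12 points.

The readings are simulated for an exercise, noise included.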